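**Retrosynthetic overview**

- The C3 ester is made from the trans-alcohol and (Z)-2-(acetoxymethyl)but-2-enoic acid (built from crotonaldehyde by way of (Z)-2-bromobut-2-en-1-ol); the C6 phenol travels as its PMB ether and is freed last.
- The dihydrofuran ring (O1–C2–C3–C3a–C7a) is opened at O1–C7a and C2–C3 together. This gives a 2-fluorobenzylic alcohol (C3 as CH2OH on C3a, F on C7a) and the gem-dibenzoate of methacrolein (C2 with its oxygen and the isopropenyl group).
- Enabling feature: the C5 acetyl group is para to C7a, so a C7a–F bond is an SNAr electrophile for the C2 oxygen. C3 is a benzylic carbinol carbon next to the C2–O1 oxygen, i.e. an anti-1,2-diol unit from an aldehyde and an α-oxyallyl nucleophile.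
- Ring order: the benzene ring is bought; the furan ring is the only ring formed (step 4), together with both stereocentres.

Key step: step 4

Remark on the chemistry: compound 1 is taken as a catalogue compound, and the ligand enantiomer in step 4 is assigned by analogy with the parent allylation, so its antipode would be used if a model run showed the opposite facial sense.

**Route**

Step 1
Reactants: 1 1-(5-bromo-4-fluoro-2-hydroxyphenyl)ethan-1-one
Product: 2 1-{5-bromo-4-fluoro-2-[(4-methoxybenzyl)oxy]phenyl}ethan-1-one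
Conditions: PMBCl (1.2 equiv), K2CO3 (2 equiv), DMF, 50 °C
Reagents that add atoms: 4-methoxybenzyl chloride, COc1ccc(CCl)cc1
Why: Williamson etherification of the chelated phenol should outpace any attack on the aryl fluoride, and the PMB ether keeps this oxygen neutral so that no phenoxide later switches off the SNAr at C7a.

Step 2
Reactants: 2 1-{5-bromo-4-fluoro-2-[(4-methoxybenzyl)oxy]phenyl}ethan-1-one
Product: 3 1-{4-fluoro-5-(hydroxymethyl)-2-[(4-methoxybenzyl)oxy]phenyl}ethan-1-one
Conditions: Bu3SnCH2OH (1.3 equiv), Pd(PPh3)4 (5 mol%), 1,4-dioxane, 90 °C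
Reagents that add atoms: (tributylstannyl)methanol, CCCC[Sn](CCCC)(CCCC)CO
Why: Migita–Kosugi–Stille coupling under neutral zerovalent-palladium catalysis should replace C–Br by C–CH2OH while leaving the activated C–F bond, the ketone and the PMB ether untouched.

Step 3
Reactants: 4 methacrolein (2-methylprop-2-enal)
Product: 5 2-methylprop-2-ene-1,1-diyl dibenzoate
Conditions: Bz2O (1.0 equiv), H2SO4 (cat.), CH2Cl2, 0 °C to rt
Reagents that add atoms: benzoic anhydride, O=C(OC(=O)c1ccccc1)c1ccccc1
Why: Acid-catalysed addition of the anhydride across the aldehyde C=O (acylal formation) should give the gem-dibenzoate, the form in which methacrolein can be ionised to an α-benzoyloxy allyl-metal nucleophile.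

Step 4
Reactants: 3 1-{4-fluoro-5-(hydroxymethyl)-2-[(4-methoxybenzyl)oxy]phenyl}ethan-1-one; 5 2-methylprop-2-ene-1,1-diyl dibenzoate
Product: 9 (2S,3R)-5-acetyl-6-[(4-methoxybenzyl)oxy]-2-(prop-1-en-2-yl)-2,3-dihydro-1-benzofuran-3-yl benzoate, via aryl aldehyde 6 (not isolated), via anti C2-benzoate adduct 7 (not isolated), via C3-benzoate C2-alcohol 8 (not isolated)
Conditions: 5 (1.5 equiv), [Ir(cod)Cl]2 (2.5 mol%), (S)-SEGPHOS (5 mol%), 4-cyano-3-nitrobenzoic acid (10 mol%), Cs2CO3 (20 mol%), THF, 90 °C, sealed tube; then Cs2CO3 (3 equiv), DMSO, 70 °C, same flask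
Reagents that add atoms: none
Why: Proposed new method: the cyclometallated trivalent iridium catalyst dehydrogenates the primary benzylic alcohol 3 to aldehyde 6 and uses the hydride to turn gem-dibenzoate 5 (loss of one benzoate) into an (E)-γ-benzoyloxy σ-methallyl iridium species that adds to 6 through a closed chair transition state to give anti adduct 7; the added Cs2CO3 then shifts the benzoyl group from the C2 oxygen to the C3 oxygen (8), and the freed C2 alkoxide displaces fluoride at C7a through a Meisenheimer intermediate stabilised by the para acetyl group, forming O1–C7a. The closest known reaction types are the iridium-catalysed transfer-hydrogenative anti-(α-acyloxy)allylation of alcohols with allylic gem-dicarboxylates, base-mediated 1,2-acyl migration in diol monoesters and alkoxide SNAr on 4-fluoroacetophenones; new are the 2-methyl donor and the merger into one operation. The furan ring closes by a 5-exo-trig addition–elimination of O1 on C7a. C3 is set by ligand-controlled facial selection at the aldehyde carbonyl, and C2 is set relative to C3 by the (E)-geometry of the σ-allyl in the chair (anti), which the acyl shift and the ring closure carry unchanged into the trans-(2S,3R) ring because no C–O bond at C2 or C3 is broken. The step needs anti over syn selectivity (E versus Z σ-allyl), aldehyde over ketone selectivity (only the primary alcohol is dehydrogenated and the aldehyde is the better electrophile) and ring closure over intermolecular substitution; the last is secured because only the C2 oxygen can reach C7a in a five-membered ring (the C3 oxygen would need a four-membered one) and because the phenol is masked as its PMB ether.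

Step 5
Reactants: 9 (2S,3R)-5-acetyl-6-[(4-methoxybenzyl)oxy]-2-(prop-1-en-2-yl)-2,3-dihydro-1-benzofuran-3-yl benzoate
Product: 10 1-[(2S,3R)-3-hydroxy-6-[(4-methoxybenzyl)oxy]-2-(prop-1-en-2-yl)-2,3-dihydro-1-benzofuran-5-yl]ethan-1-one
Conditions: K2CO3 (0.3 equiv), MeOH, 0 °C to rt
Reagents that add atoms: none
Why: Carbonate-catalysed transesterification (methanolysis) cleaves the benzoate at the acyl–oxygen bond, so C3 keeps its configuration, and with fluoride gone no SNAr side reaction remains.

Step 6
Reactants: 11 (E)-but-2-enal (crotonaldehyde)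
Product: 13 (2Z)-2-bromobut-2-enal, via 2,3-dibromobutanal 12 (not isolated)
Conditions: Br2 (1.0 equiv), CH2Cl2, 0 °C; then Et3N (1.1 equiv), 0 °C to rt
Reagents that add atoms: bromine, BrBr
Why: Bromine addition to the alkene followed by amine-induced E1cB loss of the β-bromide should give the α-bromo enal as the thermodynamically preferred (Z)-isomer (methyl trans to formyl), which fixes the side-chain geometry.

Step 7
Reactants: 13 (2Z)-2-bromobut-2-enal
Product: 14 (2Z)-2-bromobut-2-en-1-ol
Conditions: NaBH4, CeCl3·7H2O, MeOH, 0 °C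
Reagents that add atoms: none
Why: Luche reduction should give clean 1,2-reduction of the enal without touching the vinylic C–Br bond or the double-bond geometry.

Step 8
Reactants: 14 (2Z)-2-bromobut-2-en-1-ol
Product: 16 (2Z)-2-(hydroxymethyl)but-2-enoic acid, via dilithio species 15 (not isolated)
Conditions: n-BuLi (1.05 equiv), THF, −78 °C; t-BuLi (2.1 equiv), −78 °C; CO2 (gas), −78 °C to rt; aq. HCl
Reagents that add atoms: carbon dioxide, O=C=O
Why: Deprotonation of the hydroxyl followed by bromine–lithium exchange gives a configurationally stable alkenyllithium that is carboxylated with retention, so the carboxyl group ends up cis to the methyl group.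

Step 9
Reactants: 16 (2Z)-2-(hydroxymethyl)but-2-enoic acid
Product: 17 (2Z)-2-[(acetyloxy)methyl]but-2-enoic acid
Conditions: AcCl (1.5 equiv), CH2Cl2, 0 °C to rt; aqueous work-up
Reagents that add atoms: acetyl chloride, CC(Cl)=O
Why: O-Acetylation of the hydroxy acid with acetyl chloride without an amine base avoids any nucleophile that could add to the enoate, so the (Z)-geometry should be kept.

Step 10
Reactants: 10 1-[(2S,3R)-3-hydroxy-6-[(4-methoxybenzyl)oxy]-2-(prop-1-en-2-yl)-2,3-dihydro-1-benzofuran-5-yl]ethan-1-one; 17 (2Z)-2-[(acetyloxy)methyl]but-2-enoic acid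
Product: 19 (2S,3R)-5-acetyl-6-[(4-methoxybenzyl)oxy]-2-(prop-1-en-2-yl)-2,3-dihydro-1-benzofuran-3-yl (2Z)-2-[(acetyloxy)methyl]but-2-enoate, via mixed anhydride 18 (not isolated)
Conditions: 17 (1.5 equiv), 2,4,6-trichlorobenzoyl chloride, i-Pr2NEt, toluene, rt; then 10, toluene, 80 °C, no DMAP
Reagents that add atoms: none
Why: Yamaguchi-type mixed-anhydride esterification run thermally without a nucleophilic amine catalyst (the stereoconservative protocol used for angelate esters) should acylate the C3 hydroxyl at the unhindered enoyl carbonyl with retention at C3 and without Z to E isomerisation or SN2′ loss of the allylic acetate.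

Step 11
Reactants: 19 (2S,3R)-5-acetyl-6-[(4-methoxybenzyl)oxy]-2-(prop-1-en-2-yl)-2,3-dihydro-1-benzofuran-3-yl (2Z)-2-[(acetyloxy)methyl]but-2-enoate
Product: 20 (2S,3R)-5-acetyl-6-hydroxy-2-(prop-1-en-2-yl)-2,3-dihydro-1-benzofuran-3-yl (2Z)-2-[(acetyloxy)methyl]but-2-enoate
Conditions: DDQ (1.5 equiv), CH2Cl2/pH 7 phosphate buffer, 0 °C to rt
Reagents that add atoms: none
Why: DDQ oxidises the PMB ether by benzylic hydride abstraction and the oxocarbenium ion is hydrolysed under buffered neutral conditions, which should spare the benzylic ester, the allylic acetate and both alkenes.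

**Compound list**

1 | 1-(5-bromo-4-fluoro-2-hydroxyphenyl)ethan-1-one | CC(=O)c1cc(Br)c(F)cc1O | starting material
2 | 1-{5-bromo-4-fluoro-2-[(4-methoxybenzyl)oxy]phenyl}ethan-1-one | CC(=O)c1cc(Br)c(F)cc1OCc1ccc(OC)cc1 | intermediate
3 | 1-{4-fluoro-5-(hydroxymethyl)-2-[(4-methoxybenzyl)oxy]phenyl}ethan-1-one | CC(=O)c1cc(CO)c(F)cc1OCc1ccc(OC)cc1 | intermediate
4 | methacrolein (2-methylprop-2-enal) | C=C(C)C=O | starting material
5 | 2-methylprop-2-ene-1,1-diyl dibenzoate | C=C(C)C(OC(=O)c1ccccc1)OC(=O)c1ccccc1 | intermediate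
6 | 5-acetyl-2-fluoro-4-[(4-methoxybenzyl)oxy]benzaldehyde (not isolated) | CC(=O)c1cc(C=O)c(F)cc1OCc1ccc(OC)cc1 | intermediate
7 | (1R,2S)-1-{5-acetyl-2-fluoro-4-[(4-methoxybenzyl)oxy]phenyl}-1-hydroxy-3-methylbut-3-en-2-yl benzoate (anti; not isolated) | C=C(C)[C@H](OC(=O)c1ccccc1)[C@H](O)c1cc(C(C)=O)c(OCc2ccc(OC)cc2)cc1F | intermediate
8 | (1R,2S)-1-{5-acetyl-2-fluoro-4-[(4-methoxybenzyl)oxy]phenyl}-2-hydroxy-3-methylbut-3-en-1-yl benzoate (reacts as its alkoxide; not isolated) | C=C(C)[C@H](O)[C@H](OC(=O)c1ccccc1)c1cc(C(C)=O)c(OCc2ccc(OC)cc2)cc1F | intermediate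
9 | (2S,3R)-5-acetyl-6-[(4-methoxybenzyl)oxy]-2-(prop-1-en-2-yl)-2,3-dihydro-1-benzofuran-3-yl benzoate (trans) | C=C(C)[C@@H]1Oc2cc(OCc3ccc(OC)cc3)c(C(C)=O)cc2[C@H]1OC(=O)c1ccccc1 | intermediate
10 | 1-[(2S,3R)-3-hydroxy-6-[(4-methoxybenzyl)oxy]-2-(prop-1-en-2-yl)-2,3-dihydro-1-benzofuran-5-yl]ethan-1-one (trans) | C=C(C)[C@@H]1Oc2cc(OCc3ccc(OC)cc3)c(C(C)=O)cc2[C@H]1O | intermediate
11 | (E)-but-2-enal (crotonaldehyde) | C/C=C/C=O | starting material
12 | 2,3-dibromobutanal (diastereomer mixture; not isolated) | CC(Br)C(Br)C=O | intermediate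
13 | (2Z)-2-bromobut-2-enal | C/C=C(Br)/C=O | intermediate
14 | (2Z)-2-bromobut-2-en-1-ol | C/C=C(Br)/CO | intermediate
15 | lithium (2E)-2-lithiobut-2-en-1-olate (lithium in place of bromine, same geometry as 14; not isolated) | C/C=C([Li])/CO[Li] | intermediate
16 | (2Z)-2-(hydroxymethyl)but-2-enoic acid | C/C=C(C(=O)O)/CO | intermediate
17 | (2Z)-2-[(acetyloxy)methyl]but-2-enoic acid | C/C=C(C(=O)O)/COC(C)=O | intermediate
18 | (2Z)-2-[(acetyloxy)methyl]but-2-enoic 2,4,6-trichlorobenzoic anhydride (not isolated) | C/C=C(C(=O)OC(=O)c1c(Cl)cc(Cl)cc1Cl)/COC(C)=O | intermediate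
19 | (2S,3R)-5-acetyl-6-[(4-methoxybenzyl)oxy]-2-(prop-1-en-2-yl)-2,3-dihydro-1-benzofuran-3-yl (2Z)-2-[(acetyloxy)methyl]but-2-enoate | C=C(C)[C@@H]1Oc2cc(OCc3ccc(OC)cc3)c(C(C)=O)cc2[C@H]1OC(=O)/C(=C\C)COC(C)=O | intermediate
20 | (2S,3R)-5-acetyl-6-hydroxy-2-(prop-1-en-2-yl)-2,3-dihydro-1-benzofuran-3-yl (2Z)-2-[(acetyloxy)methyl]but-2-enoate | C=C(C)[C@@H]1Oc2cc(O)c(C(C)=O)cc2[C@H]1OC(=O)/C(=C\C)COC(C)=O | target

**Step count**

Total steps: 11. Longest linear sequence: 6 (steps 1, 2, 4, 5, 10, 11; the acid branch, steps 6 to 11, is equally long).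

**Steps most likely to fail**

Step 4 (proposed new method). What may go wrong: loss of the anti preference through syn/anti isomerisation of the 2-methyl-substituted allyl-iridium intermediate, slow ionisation of the hindered donor, or ring closure lagging behind intermolecular substitution at the fluoroarene. The fallback uses known chemistry and closes the ring through O1–C2 instead. It sets out from 3, which MnO2 in CH2Cl2 at rt oxidises to aldehyde 6. KOH in DMSO/H2O at rt then replaces the doubly activated fluoride to give 5-acetyl-2-hydroxy-4-[(4-methoxybenzyl)oxy]benzaldehyde F1. The chiral allylic sulfonium salt (1R,4R,5R)-4,7,7-trimethyl-6-(2-methylprop-2-en-1-yl)-6-thiabicyclo[3.2.1]octan-6-ium trifluoromethanesulfonate F2 is prepared from isothiocineole, 3-bromo-2-methylprop-1-ene and LiOTf. F2 is deprotonated with KOH in MeCN/H2O at 0 °C in the presence of F1. This asymmetric Johnson–Corey–Chaykovsky epoxidation should give the trans-epoxide (2R,3R)-2-{5-acetyl-2-hydroxy-4-[(4-methoxybenzyl)oxy]phenyl}-3-(prop-1-en-2-yl)oxirane F3, which is not isolated. Its ortho phenoxide opens it at the allylic carbon (5-exo-tet, inversion at C2) to give trans-alcohol 10 directly, where the fallback comes back to the route; step 5 then falls away. The isothiocineole enantiomer is the one expected to give the (2R,3R)-epoxide; its antipode is taken if the other sense is found.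

Step 10. What may go wrong: Z to E isomerisation of the enoate by reversible conjugate addition, SN2′ loss of the allylic acetate, or slow acylation of the hindered secondary alcohol without a catalyst. The fallback acylates with an acid that carries no allylic leaving group and installs the acetate afterwards. It sets out from 14, which TBSCl and imidazole in DMF convert into tert-butyl{[(2Z)-2-bromobut-2-en-1-yl]oxy}dimethylsilane F4. Bromine–lithium exchange with t-BuLi in THF at −78 °C and carboxylation with CO2 give (2Z)-2-{[(tert-butyldimethylsilyl)oxy]methyl}but-2-enoic acid F5. F5 is activated with 2,4,6-trichlorobenzoyl chloride and Et3N as (2Z)-2-{[(tert-butyldimethylsilyl)oxy]methyl}but-2-enoic 2,4,6-trichlorobenzoic anhydride F6. F6 is coupled with 10 in the presence of DMAP in toluene at rt to give (2S,3R)-5-acetyl-6-[(4-methoxybenzyl)oxy]-2-(prop-1-en-2-yl)-2,3-dihydro-1-benzofuran-3-yl (2Z)-2-{[(tert-butyldimethylsilyl)oxy]methyl}but-2-enoate F7. HF·pyridine in THF at 0 °C frees (2S,3R)-5-acetyl-6-[(4-methoxybenzyl)oxy]-2-(prop-1-en-2-yl)-2,3-dihydro-1-benzofuran-3-yl (2Z)-2-(hydroxymethyl)but-2-enoate F8. Ac2O and pyridine at 0 °C acetylate F8 to 19, where the fallback comes back to the route.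

Step 11. What may go wrong: slow oxidation of the electron-poor aryl PMB ether, further oxidation of the freed phenol, or loss of the para-hydroxybenzylic ester through a quinone methide. The fallback frees the phenol before the sensitive ester is present. It sets out from 10, which MgBr2·OEt2 and Me2S in CH2Cl2 at rt (chelation by the ortho acetyl group) should convert into 1-[(2S,3R)-3,6-dihydroxy-2-(prop-1-en-2-yl)-2,3-dihydro-1-benzofuran-5-yl]ethan-1-one F9. F9 is acylated with mixed anhydride 18 in toluene at 80 °C without base. The phenol, locked in a hydrogen bond to the acetyl carbonyl, should stay unreacted while the C3 hydroxyl is esterified, which gives 20 directly.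

**Further compounds**

F1 | step 4 | 5-acetyl-2-hydroxy-4-[(4-methoxybenzyl)oxy]benzaldehyde | CC(=O)c1cc(C=O)c(O)cc1OCc1ccc(OC)cc1
F2 | step 4 | (1R,4R,5R)-4,7,7-trimethyl-6-(2-methylprop-2-en-1-yl)-6-thiabicyclo[3.2.1]octan-6-ium trifluoromethanesulfonate | C[C@@H]1CC[C@@H]2C[C@H]1[S+](CC(C)=C)C2(C)C.[O-]S(=O)(=O)C(F)(F)F
F3 | step 4 | (2R,3R)-2-{5-acetyl-2-hydroxy-4-[(4-methoxybenzyl)oxy]phenyl}-3-(prop-1-en-2-yl)oxirane | C=C(C)[C@H]1O[C@@H]1c1cc(C(C)=O)c(OCc2ccc(OC)cc2)cc1O
F4 | step 10 | tert-butyl{[(2Z)-2-bromobut-2-en-1-yl]oxy}dimethylsilane | C/C=C(Br)/CO[Si](C)(C)C(C)(C)C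
F5 | step 10 | (2Z)-2-{[(tert-butyldimethylsilyl)oxy]methyl}but-2-enoic acid | C/C=C(C(=O)O)/CO[Si](C)(C)C(C)(C)C
F6 | step 10 | (2Z)-2-{[(tert-butyldimethylsilyl)oxy]methyl}but-2-enoic 2,4,6-trichlorobenzoic anhydride | C/C=C(C(=O)OC(=O)c1c(Cl)cc(Cl)cc1Cl)/CO[Si](C)(C)C(C)(C)C
F7 | step 10 | (2S,3R)-5-acetyl-6-[(4-methoxybenzyl)oxy]-2-(prop-1-en-2-yl)-2,3-dihydro-1-benzofuran-3-yl (2Z)-2-{[(tert-butyldimethylsilyl)oxy]methyl}but-2-enoate | C=C(C)[C@@H]1Oc2cc(OCc3ccc(OC)cc3)c(C(C)=O)cc2[C@H]1OC(=O)/C(=C\C)CO[Si](C)(C)C(C)(C)C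
F8 | step 10 | (2S,3R)-5-acetyl-6-[(4-methoxybenzyl)oxy]-2-(prop-1-en-2-yl)-2,3-dihydro-1-benzofuran-3-yl (2Z)-2-(hydroxymethyl)but-2-enoate | C=C(C)[C@@H]1Oc2cc(OCc3ccc(OC)cc3)c(C(C)=O)cc2[C@H]1OC(=O)/C(=C\C)CO
F9 | step 11 | 1-[(2S,3R)-3,6-dihydroxy-2-(prop-1-en-2-yl)-2,3-dihydro-1-benzofuran-5-yl]ethan-1-one | C=C(C)[C@@H]1Oc2cc(O)c(C(C)=O)cc2[C@H]1O
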